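**Retrosynthetic overview**
1. The strategy rests on the 1,3-syn pair of acetoxy carbons C3 (R) and C5 (S) of the heptane chain. The unit O-C3-C4-C5-O fits a six-membered 1,3-dioxan-2-one, so an oxygen parked on C3 can install the oxygen on C5.
2. Endgame: the three phenols are freed last from benzyl ethers and the acetates come from the syn diol. The C6-C7 bond is cut to a terminal C5-C6 epoxide plus a 3,4-bis(benzyloxy)benzyl Grignard reagent.
3. The syn epoxy alcohol comes from a cis iodocarbonate, made by IBr cyclisation of the (R)-homoallylic tert-butyl carbonate (C5-O and C6-I are formed, and C3 relays to C5).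
4. C3 and the C3-C4 bond come from a Brown allylation of the aldehyde derived from O-benzylated dihydroconiferyl alcohol.
5. Ring order: both arenes are bought. The dioxanone closes in step 5, is traded for an oxirane in step 6, and the oxirane is opened in step 7, so no ring made on the way stays in the target.

Key step: step 5

Remark on the chemistry: locants C1 to C7 run from the benzylic carbon on the 4-hydroxy-3-methoxyphenyl ring, which makes the target (3R,5S), the 1,3-syn arrangement. The allylborane is assumed to be bought as its salt-free 1 M pentane solution.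

**Step 1**
Reactants: 1 dihydroconiferyl alcohol
Product: 2 3-[4-(benzyloxy)-3-methoxyphenyl]propan-1-ol
Conditions: BnBr, K2CO3, acetone, reflux
Reagents that add atoms: benzyl bromide, BrCc1ccccc1
Why: Williamson ether synthesis in which K2CO3 deprotonates only the phenol, so the primary alcohol should stay free.

**Step 2**
Reactants: 2 3-[4-(benzyloxy)-3-methoxyphenyl]propan-1-ol
Product: 3 3-[4-(benzyloxy)-3-methoxyphenyl]propanal
Conditions: TEMPO (10 mol %), PhI(OAc)2, CH2Cl2, rt
Reagents that add atoms: none
Why: Oxoammonium-mediated (TEMPO/diacetoxyiodobenzene) oxidation of a primary alcohol, which should stop at the aldehyde in dry CH2Cl2 and leave the aryl ethers alone.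

**Step 3**
Reactants: 3 3-[4-(benzyloxy)-3-methoxyphenyl]propanal; 4 (−)-B-allyldiisopinocampheylborane (both isopinocampheyl groups derived from (+)-α-pinene)
Product: 6 (3R)-1-[4-(benzyloxy)-3-methoxyphenyl]hex-5-en-3-ol, via diisopinocampheylborinate ester 5 (not isolated)
Conditions: 4 (1 M in pentane), Et2O, −100 → −78 °C; then 3 M NaOH, 30% H2O2, 0 °C → rt
Reagents that add atoms: (−)-B-allyldiisopinocampheylborane 4, C=CCB([C@@H]1C[C@@H]2C[C@H]([C@H]1C)C2(C)C)[C@@H]1C[C@@H]2C[C@H]([C@H]1C)C2(C)C
Why: Brown asymmetric allylboration through a closed chair Zimmerman-Traxler transition state, in which the isopinocampheyl groups from (+)-α-pinene direct the allyl group to the Si face of the aldehyde so that C3 is set as R, after which alkaline H2O2 cleaves borinate 5.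

**Step 4**
Reactants: 6 (3R)-1-[4-(benzyloxy)-3-methoxyphenyl]hex-5-en-3-ol; 7 di-tert-butyl dicarbonate
Product: 8 tert-butyl (3R)-1-[4-(benzyloxy)-3-methoxyphenyl]hex-5-en-3-yl carbonate
Conditions: Boc2O, DMAP (0.3 equiv), MeCN, rt
Reagents that add atoms: di-tert-butyl dicarbonate 7, CC(C)(C)OC(=O)OC(=O)OC(C)(C)C
Why: DMAP-catalysed O-tert-butoxycarbonylation (nucleophilic acyl-transfer catalysis) that acylates on oxygen without touching the C3-O bond, so the R configuration is kept.

**Step 5**
Reactants: 8 tert-butyl (3R)-1-[4-(benzyloxy)-3-methoxyphenyl]hex-5-en-3-yl carbonate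
Product: 10 (4R,6R)-4-{2-[4-(benzyloxy)-3-methoxyphenyl]ethyl}-6-(iodomethyl)-1,3-dioxan-2-one, via tert-butoxydioxanylium bromide 9 (not isolated)
Conditions: IBr (1.1 equiv, 1 M in CH2Cl2), PhMe, −85 °C; cold quench with aq. Na2S2O3/NaHCO3
Reagents that add atoms: iodine monobromide, IBr
Why: IBr adds reversibly to the C5=C6 alkene to give an iodonium ion, the carbonyl oxygen of the C3 carbonate opens it at the more substituted carbon C5, and the dioxanylium ion 9 formed in this way sheds isobutene and HBr to leave the neutral cyclic carbonate. This is the established iodocarbonate cyclisation of homoallylic tert-butyl carbonates, a member of the halocyclisation family of electrophilic cyclofunctionalisations. The one ring made, the 1,3-dioxan-2-one, closes in the 6-exo mode, since 7-endo attack at the terminal carbon C6 is disfavoured both electronically and by ring size. The new stereocentre C5 is controlled by C3, because in the chair-like transition state the arylethyl chain on C3 and the developing CH2I arm both lie equatorial, so the C5-O bond forms cis to the C3 substituent and ring carbon C6 becomes R. The step needs 1,3-syn diastereoselectivity, which that chair supplies best at −85 °C in toluene, and chemoselectivity for the alkene over the dialkoxyarene, which the low temperature, the slight excess of IBr, the fast intramolecular capture and the cold reductive quench should secure. No other alkene or internal nucleophile competes, because the phenol is capped as its benzyl ether and the alcohol as the carbonate itself.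

**Step 6**
Reactants: 10 (4R,6R)-4-{2-[4-(benzyloxy)-3-methoxyphenyl]ethyl}-6-(iodomethyl)-1,3-dioxan-2-one
Product: 12 (2R)-4-[4-(benzyloxy)-3-methoxyphenyl]-1-[(2R)-oxiran-2-yl]butan-2-ol, via iodohydrin diol 11 (not isolated)
Conditions: K2CO3 (3 equiv), MeOH, 0 °C → rt
Reagents that add atoms: none
Why: Methanolysis (transesterification) of the cyclic carbonate followed by an intramolecular Williamson 3-exo-tet displacement of iodide by the C5 alkoxide, which breaks neither the C3-O nor the C5-O bond and so keeps both configurations.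

**Step 7**
Reactants: 12 (2R)-4-[4-(benzyloxy)-3-methoxyphenyl]-1-[(2R)-oxiran-2-yl]butan-2-ol; 13 3,4-bis(benzyloxy)benzyl chloride
Product: 15 (3R,5S)-1-[4-(benzyloxy)-3-methoxyphenyl]-7-[3,4-bis(benzyloxy)phenyl]heptane-3,5-diol, via benzylic Grignard reagent 14 (not isolated)
Conditions: 13 (3 equiv, slow addition), Mg turnings, THF, 0 °C (ca. 0.3 M); CuI (20 mol %), −40 °C; then 12, THF, −40 → −10 °C; aq. NH4Cl
Reagents that add atoms: 3,4-bis(benzyloxy)benzyl chloride 13, ClCc1ccc(OCc2ccccc2)c(OCc2ccccc2)c1
Why: Copper-catalysed Grignard opening of a terminal epoxide by SN2 attack at the unsubstituted carbon C6, which forms C6-C7 and leaves C5 untouched, with one equivalent of 14 spent on deprotonating the C3 hydroxyl.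

**Step 8**
Reactants: 15 (3R,5S)-1-[4-(benzyloxy)-3-methoxyphenyl]-7-[3,4-bis(benzyloxy)phenyl]heptane-3,5-diol
Product: 16 (3R,5S)-1-[4-(benzyloxy)-3-methoxyphenyl]-7-[3,4-bis(benzyloxy)phenyl]heptane-3,5-diyl diacetate
Conditions: Ac2O, pyridine, DMAP (cat.), CH2Cl2, 0 °C → rt
Reagents that add atoms: acetic anhydride, CC(=O)OC(C)=O
Why: DMAP-catalysed acetylation of the only two free hydroxyl groups, an O-acylation that does not affect either stereocentre.

**Step 9**
Reactants: 16 (3R,5S)-1-[4-(benzyloxy)-3-methoxyphenyl]-7-[3,4-bis(benzyloxy)phenyl]heptane-3,5-diyl diacetate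
Product: 17 (3R,5S)-7-(3,4-dihydroxyphenyl)-1-(4-hydroxy-3-methoxyphenyl)heptane-3,5-diyl diacetate (CNP0315129.1)
Conditions: H2 (1 atm), 10% Pd/C, EtOAc, rt; filtration under argon
Reagents that add atoms: none
Why: Heterogeneous catalytic hydrogenolysis cleaves the three aryl benzyl ethers, while the secondary acetates, being neither benzylic nor allylic, should survive in the neutral aprotic solvent without transesterification.

**Compound list**
1 | dihydroconiferyl alcohol, 3-(4-hydroxy-3-methoxyphenyl)propan-1-ol | COc1cc(CCCO)ccc1O | starting material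
2 | 3-[4-(benzyloxy)-3-methoxyphenyl]propan-1-ol | COc1cc(CCCO)ccc1OCc1ccccc1 | intermediate
3 | 3-[4-(benzyloxy)-3-methoxyphenyl]propanal | COc1cc(CCC=O)ccc1OCc1ccccc1 | intermediate
4 | (−)-B-allyldiisopinocampheylborane, from (+)-α-pinene | C=CCB([C@@H]1C[C@@H]2C[C@H]([C@H]1C)C2(C)C)[C@@H]1C[C@@H]2C[C@H]([C@H]1C)C2(C)C | starting material
5 | (3R)-1-[4-(benzyloxy)-3-methoxyphenyl]hex-5-en-3-yl diisopinocampheylborinate | COc1cc(CC[C@H](CC=C)OB([C@@H]2C[C@@H]3C[C@H]([C@H]2C)C3(C)C)[C@@H]2C[C@@H]3C[C@H]([C@H]2C)C3(C)C)ccc1OCc1ccccc1 | intermediate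
6 | (3R)-1-[4-(benzyloxy)-3-methoxyphenyl]hex-5-en-3-ol | COc1cc(CC[C@@H](O)CC=C)ccc1OCc1ccccc1 | intermediate
7 | di-tert-butyl dicarbonate | CC(C)(C)OC(=O)OC(=O)OC(C)(C)C | starting material
8 | tert-butyl (3R)-1-[4-(benzyloxy)-3-methoxyphenyl]hex-5-en-3-yl carbonate | COc1cc(CC[C@H](CC=C)OC(=O)OC(C)(C)C)ccc1OCc1ccccc1 | intermediate
9 | (4R,6R)-4-{2-[4-(benzyloxy)-3-methoxyphenyl]ethyl}-2-tert-butoxy-6-(iodomethyl)-1,3-dioxan-2-ylium bromide | COc1cc(CC[C@@H]2C[C@H](CI)O[C+](OC(C)(C)C)O2)ccc1OCc1ccccc1.[Br-] | intermediate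
10 | (4R,6R)-4-{2-[4-(benzyloxy)-3-methoxyphenyl]ethyl}-6-(iodomethyl)-1,3-dioxan-2-one | COc1cc(CC[C@@H]2C[C@H](CI)OC(=O)O2)ccc1OCc1ccccc1 | intermediate
11 | (2R,4R)-6-[4-(benzyloxy)-3-methoxyphenyl]-1-iodohexane-2,4-diol | COc1cc(CC[C@@H](O)C[C@@H](O)CI)ccc1OCc1ccccc1 | intermediate
12 | (2R)-4-[4-(benzyloxy)-3-methoxyphenyl]-1-[(2R)-oxiran-2-yl]butan-2-ol | COc1cc(CC[C@@H](O)C[C@@H]2CO2)ccc1OCc1ccccc1 | intermediate
13 | 3,4-bis(benzyloxy)benzyl chloride | ClCc1ccc(OCc2ccccc2)c(OCc2ccccc2)c1 | starting material
14 | 3,4-bis(benzyloxy)benzylmagnesium chloride | Cl[Mg]Cc1ccc(OCc2ccccc2)c(OCc2ccccc2)c1 | intermediate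
15 | (3R,5S)-1-[4-(benzyloxy)-3-methoxyphenyl]-7-[3,4-bis(benzyloxy)phenyl]heptane-3,5-diol | COc1cc(CC[C@@H](O)C[C@@H](O)CCc2ccc(OCc3ccccc3)c(OCc3ccccc3)c2)ccc1OCc1ccccc1 | intermediate
16 | (3R,5S)-1-[4-(benzyloxy)-3-methoxyphenyl]-7-[3,4-bis(benzyloxy)phenyl]heptane-3,5-diyl diacetate | COc1cc(CC[C@H](C[C@H](CCc2ccc(OCc3ccccc3)c(OCc3ccccc3)c2)OC(C)=O)OC(C)=O)ccc1OCc1ccccc1 | intermediate
17 | (3R,5S)-7-(3,4-dihydroxyphenyl)-1-(4-hydroxy-3-methoxyphenyl)heptane-3,5-diyl diacetate | COc1cc(CC[C@H](C[C@H](CCc2ccc(O)c(O)c2)OC(C)=O)OC(C)=O)ccc1O | target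

Total step count: 9. Longest linear sequence: 9 steps (1 to 17). Compounds 4, 7 and 13 enter as purchased materials.

**Steps most likely to fail**

Step 5 (key step). Electrophilic iodination of the electron-rich dialkoxyarene may compete with activation of the alkene. The cis preference may also erode if the closure is not kept cold throughout.
- The fallback replaces the C3-to-C5 relay by catalyst control; it sets out from 6 and comes back at 12.
- Alcohol 6 is silylated (TBSCl, imidazole, DMF) to the tert-butyldimethylsilyl ether F1.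
- mCPBA in CH2Cl2 then gives the silyloxy epoxide as a mixture of C5 epimers F2.
- A Jacobsen hydrolytic kinetic resolution follows, using about half an equivalent of water. The catalyst is the acetate of trivalent cobalt bound to (R,R)-N,N'-bis(3,5-di-tert-butylsalicylidene)cyclohexane-1,2-diamine, the enantiomer that leaves (R)-alkyloxiranes unreacted.
- This should leave the syn silyloxy epoxide F3 untouched while its C5 epimer is hydrolysed to the silyloxy 1,2-diol F4, which is removed by chromatography.
- TBAF in THF then frees 12.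

Step 7. Wurtz-type homocoupling may consume the electron-rich benzylic chloride while its Grignard reagent is being formed. The magnesium alkoxide of the epoxy alcohol may also open slowly, with chlorohydrin formation as a drain.
- The fallback uses a sulfone-stabilised benzylic carbanion instead of a benzylic organometallic; it sets out from 12 and 13 and comes back at 15.
- Chloride 13 and PhSO2Na in DMF give 3,4-bis(benzyloxy)benzyl phenyl sulfone F5.
- F5 is lithiated with n-BuLi (THF, −78 °C, in excess so that the C3 hydroxyl is deprotonated as well).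
- The lithiated sulfone opens 12 at C6 in THF/DMPU on warming to rt, giving the γ-hydroxy sulfone diol F6 as a pair of C7 epimers.
- Reductive desulfonylation with sodium amalgam and Na2HPO4 in MeOH removes the sulfonyl group and the C7 stereocentre and should deliver 15.

Step 3. Facial discrimination on this unbranched aldehyde may be incomplete. Any shortfall in enantiomeric purity is carried to the target, because C5 is derived from C3.
- The fallback takes the C3 configuration from a kinetic resolution and forms C4-C5 instead of C3-C4; it sets out from 3 and comes back at 6.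
- Corey-Chaykovsky methylenation of 3 (trimethylsulfonium iodide, NaH, DMSO/THF) gives the racemic arylethyl oxirane F7.
- Hydrolytic kinetic resolution with the same (R,R)-configured cobalt acetate complex and 0.55 equivalents of water should leave the (R)-oxirane F8 and convert its enantiomer into the (S)-butane-1,2-diol F9.
- Opening of F8 at its terminal carbon with vinylmagnesium bromide and CuI (10 mol %) in THF at −30 °C gives 6.

**Further compounds**
F1 | step 5 | tert-butyl({(3R)-1-[4-(benzyloxy)-3-methoxyphenyl]hex-5-en-3-yl}oxy)dimethylsilane | COc1cc(CC[C@H](CC=C)O[Si](C)(C)C(C)(C)C)ccc1OCc1ccccc1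
F2 | step 5 | tert-butyl({(2R)-4-[4-(benzyloxy)-3-methoxyphenyl]-1-(oxiran-2-yl)butan-2-yl}oxy)dimethylsilane, both epimers at the oxirane carbon | COc1cc(CC[C@H](CC2CO2)O[Si](C)(C)C(C)(C)C)ccc1OCc1ccccc1
F3 | step 5 | tert-butyl({(2R)-4-[4-(benzyloxy)-3-methoxyphenyl]-1-[(2R)-oxiran-2-yl]butan-2-yl}oxy)dimethylsilane | COc1cc(CC[C@H](C[C@@H]2CO2)O[Si](C)(C)C(C)(C)C)ccc1OCc1ccccc1
F4 | step 5 | (2S,4R)-6-[4-(benzyloxy)-3-methoxyphenyl]-4-[(tert-butyldimethylsilyl)oxy]hexane-1,2-diol | COc1cc(CC[C@H](C[C@H](O)CO)O[Si](C)(C)C(C)(C)C)ccc1OCc1ccccc1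
F5 | step 7 | 3,4-bis(benzyloxy)benzyl phenyl sulfone | O=S(=O)(Cc1ccc(OCc2ccccc2)c(OCc2ccccc2)c1)c1ccccc1
F6 | step 7 | (3R,5R)-1-[4-(benzyloxy)-3-methoxyphenyl]-7-[3,4-bis(benzyloxy)phenyl]-7-(phenylsulfonyl)heptane-3,5-diol, both C7 epimers; C5 has the same spatial arrangement as in 15 and only its descriptor changes | COc1cc(CC[C@@H](O)C[C@@H](O)CC(c2ccc(OCc3ccccc3)c(OCc3ccccc3)c2)S(=O)(=O)c2ccccc2)ccc1OCc1ccccc1
F7 | step 3 | racemic 2-{2-[4-(benzyloxy)-3-methoxyphenyl]ethyl}oxirane | COc1cc(CCC2CO2)ccc1OCc1ccccc1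
F8 | step 3 | (2R)-2-{2-[4-(benzyloxy)-3-methoxyphenyl]ethyl}oxirane | COc1cc(CC[C@@H]2CO2)ccc1OCc1ccccc1
F9 | step 3 | (2S)-4-[4-(benzyloxy)-3-methoxyphenyl]butane-1,2-diol | COc1cc(CC[C@H](O)CO)ccc1OCc1ccccc1
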